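**Assumption:** the SMILES is taken as the definition of dysidenone A (bolinaquinone-type skeleton). Terpenoid numbering is used: ring A = C1–C5, C10; ring B = C5–C10; C11 = CH2 linker; β = face of the C5 methyl. The route is a paper design; nothing has been run.

## Retrosynthetic overview
1. Dysidenone A ⇐ hydroxyquinone 19 (bolinaquinone) by benzilic-ester ring contraction (adds MeOH, six-ring → cyclopentenone).
2. Quinone ring ⇐ 4-alkynyl-4-hydroxycyclobutenone 17 by thermal 4π-electrocyclic opening/ring closure; 17 ⇐ squarate 14 + neopentyl-lithium from iodide 12 + methoxyethyne.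
3. C8/C9 ⇐ Δ8-enal 8 by α-face hydride, then α-face methylation; ring B ⇐ intramolecular aldol condensation of keto-aldehyde 6.
4. Ring A (C5 quaternary, C10, Δ3) ⇐ (1R,5R)-(+)-verbenone: cuprate addition anti to the CMe2 bridge, then cyclobutane cleavage (C10 is the verbenone bridgehead).
5. Ring order: A (bought) → B (aldol) → oxygenated six-ring (electrocyclic cascade) → contraction to the cyclopentenone.

## Route

**Step 1**
Reactants: 1, (1R,5R)-(+)-verbenone; 2, pent-4-enylmagnesium bromide
Product: 3, (1R,4S,5S)-3,4,6,6-tetramethyl-4-(pent-4-enyl)bicyclo[3.1.1]heptan-2-one (C3 epimers; pentenyl anti to the CMe2 bridge)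
Conditions: 2, CuBr·SMe2 (10 mol %), TMSCl, THF, −78 → −20 °C; then MeLi, 0 °C; MeI, DMPU, −78 °C → rt
Reagents that add atoms: 2, C=CCCC[Mg]Br; iodomethane, CI
Why: Cu-catalysed conjugate addition occurs on the face opposite the gem-dimethyl bridge, setting the C5 quaternary centre (5-Me cis to the future C9 unit); the regenerated enolate is methylated at the only enolisable carbon.

**Step 2**
Reactants: 3
Product: 4, 4-(2-chloropropan-2-yl)-2,3-dimethyl-3-(pent-4-enyl)cyclohexanone (ring configuration as in 5)
Conditions: HCl (g), AcOH, 15 °C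
Reagents that add atoms: hydrogen chloride, Cl
Why: Acid-promoted cleavage of the cyclobutane bond α to the ketone (as in pinane → menthane openings) gives the enol and a tertiary cation trapped as chloride; the bridgehead becomes C10 untouched.

**Step 3**
Reactants: 4
Product: 5, (2RS,3S,4S)-2,3-dimethyl-3-(pent-4-enyl)-4-(prop-1-en-2-yl)cyclohexanone
Conditions: DBU, PhMe, 100 °C
Reagents that add atoms: none
Why: E2 dehydrochlorination with a bulky base removes a methyl hydrogen (Hofmann) to give the isopropenyl group; the minor isopropylidene isomer is removed by chromatography.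

**Step 4**
Reactants: 5
Product: 6, (3S,4S)-2,3-dimethyl-3-(pent-4-enyl)-4-(prop-1-en-2-yl)cyclohex-1-enyl triflate
Conditions: Tf2O, 2,6-di-tert-butyl-4-methylpyridine, CH2Cl2, 0 °C → rt
Reagents that add atoms: triflic anhydride, O=S(=O)(OS(=O)(=O)C(F)(F)F)C(F)(F)F
Why: Equilibrating enol triflation favours the more substituted (tetrasubstituted, future C3=C4) enol triflate; the minor regioisomer is separated.

**Step 5**
Reactants: 6
Product: 7, (3S,4R)-4-acetyl-2,3-dimethyl-3-(4-oxobutyl)cyclohex-1-enyl triflate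
Conditions: OsO4 (2 mol %), NaIO4, 2,6-lutidine, dioxane/H2O, rt
Reagents that add atoms: OsO4, O=[Os](=O)(=O)=O; NaIO4, [Na+].[O-]I(=O)(=O)=O (with water)
Why: Lemieux–Johnson cleavage of both terminal alkenes (isopropenyl → acetyl, pentenyl → butanal); the electron-poor tetrasubstituted enol triflate is inert.

**Step 6**
Reactants: 7
Product: 8, trans-fused 8-formyl-4,5β,9-trimethyl-Δ3,Δ8-octalin-3-yl triflate (10α-H)
Conditions: piperidine, AcOH, PhH, 60 °C
Reagents that add atoms: none
Why: Enamine-mediated intramolecular aldol condensation (aldehyde α-carbon C8 onto the C9 methyl ketone) closes ring B as the conjugated enal; C5 and C10 are carried through unchanged, although C10 is epimerisable here, so conditions are kept mild.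

**Step 7**
Reactants: 8
Product: 9, 4,5β,9-trimethyl-Δ3,Δ8-octalin-8-carbaldehyde (10α-H)
Conditions: Pd(OAc)2, PPh3, n-Bu3N, HCO2H, DMF, 60 °C
Reagents that add atoms: none
Why: Pd-catalysed formate reduction of the vinyl triflate gives the trisubstituted Δ3 alkene with the C4 methyl in place.

**Step 8**
Reactants: 9
Product: 10, 4,5β,9β-trimethyl-Δ3-octalin-8-carbaldehyde (9α-H, 10α-H; C8 epimers)
Conditions: [(Ph3P)CuH]6 (Stryker's reagent), PhMe, rt; aq. NH4Cl
Reagents that add atoms: none
Why: Chemoselective 1,4-reduction of the enal; the bulky copper hydride attacks C9 from the α-face, opposite the axial 5β-methyl, giving 9β-Me.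

**Step 9**
Reactants: 10
Product: 11, 4,5β,8α,9β-tetramethyl-Δ3-octalin-8β-carbaldehyde (10α-H)
Conditions: t-BuOK, MeI, THF, 0 °C
Reagents that add atoms: iodomethane, CI
Why: α-Methylation of the exocyclic aldehyde enolate from the α-face, anti to the adjacent axial 9β-methyl, sets the C8 quaternary centre (8α-Me, 8β-CHO).

**Step 10**
Reactants: 11
Product: 12, the 8β-hydroxymethyl compound (neopentyl alcohol)
Conditions: NaBH4, MeOH, 0 °C
Reagents that add atoms: none
Why: Simple carbonyl reduction; no stereocentre is affected.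

**Step 11**
Reactants: 12
Product: 13, the 8β-iodomethyl compound
Conditions: I2, PPh3, imidazole, PhMe, 90 °C
Reagents that add atoms: iodine, II
Why: Appel-type iodination; works at neopentyl carbons with heating and cannot rearrange by SN2.

**Step 12**
Reactants: 13; 14, di-tert-butyl squarate
Product: 15, 3-tert-butoxy-4-[(decalinyl)methyl]cyclobut-3-ene-1,2-dione
Conditions: 13, t-BuLi (2.1 equiv), Et2O, −78 °C; add to 14, THF, −78 °C; then TFAA, −78 → 0 °C
Reagents that add atoms: none besides reactant 14
Why: Li–I exchange, 1,2-addition to the squarate and TFAA-induced transposition (Liebeskind–Moore protocol) give the alkyl-alkoxy cyclobutenedione.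

**Step 13**
Reactants: 15; 16, methoxyethyne (as lithium acetylide)
Product: 17, 3-tert-butoxy-4-hydroxy-4-(methoxyethynyl)-2-[(decalinyl)methyl]cyclobut-2-enone (carbinol epimers)
Conditions: 16, n-BuLi, THF, −78 °C; then 15, −78 °C
Reagents that add atoms: 16, COC#C
Why: The acetylide adds to the more electrophilic carbonyl, the one next to C–OtBu (the other is a vinylogous ester), fixing the later oxygenation pattern.

**Step 14**
Reactants: 17
Product: 18, 2-tert-butoxy-5-methoxy-3-[(decalinyl)methyl]-1,4-benzoquinone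
Conditions: PhMe, 110 °C
Reagents that add atoms: none
Why: Moore rearrangement: conrotatory 4π-electrocyclic opening of the cyclobutenone (OH rotates outward) gives the (Z)-enynylketene, which ring-closes (via a diradical, then H-transfer) to the quinone; the oxygenated six-ring forms here with OMe and CH2R flanking the same carbonyl.

**Step 15**
Reactants: 18
Product: 19, bolinaquinone: 2-hydroxy-5-methoxy-3-[(decalinyl)methyl]-1,4-benzoquinone
Conditions: TFA, CH2Cl2, −20 → 0 °C, short
Reagents that add atoms: none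
Why: Acidolysis of the tert-butyl vinylogous ester (loss of isobutene) is much faster than protonation of the Δ3 alkene at low temperature.

**Step 16**
Reactants: 19
Product: 20, dysidenone A
Conditions: NaOMe, MeOH, 0 °C → rt, Ar; AcOH quench; HPLC
Reagents that add atoms: sodium methoxide/methanol, [Na+].[O-]C
Why: Benzilic-ester rearrangement of the hydroxyquinone in its 1,2-dione form (methoxide adds to C2′, C3′ migrates to C1′) contracts the ring to the hydroxy ester. C8 is too remote to bias the new ring, so about 1:1 of 20 and its (1R,5S)-ring epimer is expected; the ring CH is enolisable and equilibrates, and the isomers are separated by HPLC.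

## Compound list
1 | (1R,5R)-(+)-verbenone | CC1=CC(=O)[C@@H]2C[C@H]1C2(C)C | starting material
2 | pent-4-enylmagnesium bromide | C=CCCC[Mg]Br | starting material
3 | (1R,4S,5S)-3,4,6,6-tetramethyl-4-(pent-4-enyl)bicyclo[3.1.1]heptan-2-one | C[C@@]1(CCCC=C)C(C)C(=O)[C@@H]2C[C@H]1C2(C)C | intermediate
4 | 4-(2-chloropropan-2-yl)-2,3-dimethyl-3-(pent-4-enyl)cyclohexanone | O=C1CC[C@@H](C(C)(C)Cl)[C@](C)(CCCC=C)C1C | intermediate
5 | (2RS,3S,4S)-2,3-dimethyl-3-(pent-4-enyl)-4-(prop-1-en-2-yl)cyclohexanone | O=C1CC[C@@H](C(C)=C)[C@](C)(CCCC=C)C1C | intermediate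
6 | (3S,4S)-2,3-dimethyl-3-(pent-4-enyl)-4-(prop-1-en-2-yl)cyclohex-1-enyl triflate | C=CCCC[C@]1(C)C(C)=C(OS(=O)(=O)C(F)(F)F)CC[C@H]1C(C)=C | intermediate
7 | (3S,4R)-4-acetyl-2,3-dimethyl-3-(4-oxobutyl)cyclohex-1-enyl triflate | O=CCCC[C@]1(C)C(C)=C(OS(=O)(=O)C(F)(F)F)CC[C@H]1C(C)=O | intermediate
8 | trans-fused 8-formyl-4,5β,9-trimethyl-Δ3,Δ8-octalin-3-yl triflate | O=CC1=C(C)[C@@H]2CCC(OS(=O)(=O)C(F)(F)F)=C(C)[C@@]2(C)CC1 | intermediate
9 | 4,5β,9-trimethyl-Δ3,Δ8-octalin-8-carbaldehyde (10α-H) | O=CC1=C(C)[C@@H]2CCC=C(C)[C@@]2(C)CC1 | intermediate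
10 | 4,5β,9β-trimethyl-Δ3-octalin-8-carbaldehyde (C8 epimers) | O=CC1CC[C@]2(C)C(C)=CCC[C@H]2[C@H]1C | intermediate
11 | 4,5β,8α,9β-tetramethyl-Δ3-octalin-8β-carbaldehyde | O=C[C@@]1(C)CC[C@]2(C)C(C)=CCC[C@H]2[C@H]1C | intermediate
12 | 8β-(hydroxymethyl)-4,5β,8α,9β-tetramethyl-Δ3-octalin | OC[C@@]1(C)CC[C@]2(C)C(C)=CCC[C@H]2[C@H]1C | intermediate
13 | 8β-(iodomethyl)-4,5β,8α,9β-tetramethyl-Δ3-octalin | IC[C@@]1(C)CC[C@]2(C)C(C)=CCC[C@H]2[C@H]1C | intermediate
14 | di-tert-butyl squarate | CC(C)(C)OC1=C(OC(C)(C)C)C(=O)C1=O | starting material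
15 | 3-tert-butoxy-4-[(decalinyl)methyl]cyclobut-3-ene-1,2-dione | O=C1C(=O)C(OC(C)(C)C)=C1C[C@@]1(C)CC[C@]2(C)C(C)=CCC[C@H]2[C@H]1C | intermediate
16 | methoxyethyne (used as lithium acetylide) | COC#C | starting material
17 | 3-tert-butoxy-4-hydroxy-4-(methoxyethynyl)-2-[(decalinyl)methyl]cyclobut-2-enone | O=C1C(C[C@@]2(C)CC[C@]3(C)C(C)=CCC[C@H]3[C@H]2C)=C(OC(C)(C)C)C1(O)C#COC | intermediate
18 | 2-tert-butoxy-5-methoxy-3-[(decalinyl)methyl]-1,4-benzoquinone | O=C1C(OC)=CC(=O)C(OC(C)(C)C)=C1C[C@@]1(C)CC[C@]2(C)C(C)=CCC[C@H]2[C@H]1C | intermediate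
19 | bolinaquinone (2-hydroxy-5-methoxy-3-[(decalinyl)methyl]-1,4-benzoquinone) | O=C1C(OC)=CC(=O)C(O)=C1C[C@@]1(C)CC[C@]2(C)C(C)=CCC[C@H]2[C@H]1C | intermediate
20 | dysidenone A, methyl (1S,5R)-1-hydroxy-3-methoxy-4-oxo-5-{[(1R,2R,4aS,8aS)-1,2,4a,5-tetramethyl-1,2,3,4,4a,7,8,8a-octahydronaphthalen-2-yl]methyl}cyclopent-2-ene-1-carboxylate | COC(=O)[C@]1(O)C=C(OC)C(=O)[C@@H]1C[C@@]1(C)CC[C@]2(C)C(C)=CCC[C@H]2[C@H]1C | target

("Decalinyl" = the 4,5β,8α,9β-tetramethyl-Δ3-octalin-8β-yl unit of 11.)

## Totals
Total steps: 16. Longest linear sequence: 16 (from 1; compounds 2, 14 and 16 are bought or made in situ).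

## Three steps most likely to fail, with fallbacks
1. **Step 16 (ring contraction).** The hydroxyquinone anion is a poor electrophile, and there is no control of the two ring stereocentres (at best about half the product is 20). Fallback: build the cyclopentenone by aldol closure instead. Add the alkyllithium from 13 to methyl 5-formyl-4-methoxyfuran-2-carboxylate, deoxygenate the carbinol, open the furan oxidatively (NBS/aq. acetone or 1O2) to the (Z)-ene-dione keto-ester, and close C1–C5 of the ring with K2CO3/MeOH.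
2. **Step 4 (regioselective Δ3 enol triflate).** It relies on thermodynamic enolisation toward the carbon next to the quaternary centre; a Δ2/Δ3 mixture is possible. Fallback: make the enolate regiospecifically. In step 1 trap the cuprate enolate with Eschenmoser's salt and eliminate to the α-methylene ketone; after cyclobutane cleavage, L-Selectride 1,4-reduction with PhNTf2 trapping can only give the C3=C4 triflate.
3. **Step 8 (conjugate reduction of the tetrasubstituted enal).** Both reactivity and α-face selectivity at C9 are uncertain. Fallback: reorder so that hydrogenation can be used. Protect the C3 ketone of 5 as a dioxolane (no triflate), run steps 5–6, hydrogenate the enal over Pd/C when it is the only C=C (α-face), methylate C8, then unveil Δ3 afterwards (ketal hydrolysis, enol triflate, Pd/HCO2H).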